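Time sorts this flask into rungs, and the charges and questions come first.

| setting | Tuesday's | Wednesday's | flask |
|---|---|---|---|
| starting material | 0.20 M | 0.20 M | 0.20 M |
| first nucleophile | 0.20 M | 0.31 M | 0.140 M |
| second nucleophile | 0.36 M | 0.36 M | 0.360 M |
| remark | run made earlier | run made earlier |  |
| time |  |  | 5.0 h |

- Tuesday's (time / h: other capture product / %, target / %, starting material / %): 0.417: 22.6, 35.6, 13.4; 0.667: 24.9, 39.1, 4.7; 1.00: 24.3, 39.6, 2.8; 1.33: 23.7, 41.5, 0; 2.00: 25.4, 40.6, 0; 3.00: 23.8, 39.7, 0.3; 5.00: 25.0, 40.9, 0
- Wednesday's (time / h: other capture product / %, target / %, starting material / %): 0.667: 18.6, 50.5, 5.4; 1.33: 21.2, 53.7, 1.4; 2.00: 19.8, 52.1, 0.1; 3.00: 20.9, 51.5, 0.3; 4.00: 18.1, 52.8, 0; 5.00: 20.2, 51.7, 0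

(standard deviation of a reading: 1 percentage point)

1. share of other capture product in other capture product plus target at 20 s
2. share of other capture product in other capture product plus target at 5.0 h

- a reading or a percentage of target counts all its forms, free or not

On the fastest rung I assume an unseen intermediate, captured as soon as it forms and held at quasi-steady state. The next rung is the decay of the starting material. At 0.667 h its rate constant reads 4.58 h⁻¹ in Tuesday's run with 0.20 M of first nucleophile, and 4.38 h⁻¹ in Wednesday's with 0.31 M. The two readings are alike although the charges of first nucleophile differ, so I take this as the rate-limiting step, with a half-life reading 0.151 h. On the slowest rung, the later readings of both products in Tuesday's and Wednesday's runs stay flat within the scatter.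

I assume that target and other capture product form in the ratio S[B]/[D], where [B] and [D] are the concentrations of first and second nucleophile. The share of other capture product is then h = [D]/([D] + S[B]). I define S, a selectivity factor, as the last reading of target over the last reading of other capture product, times charged second over charged first nucleophile. It reads 2.94 in Tuesday's run and 2.97 in Wednesday's, and I carry their mean, 2.96.

At 20 s, far shorter than the half-life, about 2.51% of the starting material has reacted. With the flask's charges I get h = 46.5%, and I hold that for both times.

The forecast, on the ground that “capture looks irreversible”, says 42.4% (39.5% to 45.5%) at 20 s and 47.3% (44.5% to 50%) at 5.0 h. My early share is higher than the forecast's.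

The flask gives 49.1% at 20 s and 47.0% at 5.0 h, so h lies 2.6 percentage points below the first and 0.50 points below the second.

    2 second nucleophile → self-condensation product (k = 6.70 × 10⁻⁴ L mol⁻¹ s⁻¹)
    crystals ⇌ target, rate k2*(cs2 - [target]) while solid is left; crystals form when [target] > cs2 (solubility = 39.0 mM, k = 0.200 s⁻¹)
    first nucleophile + intermediate → target (k = 0.930 L mol⁻¹ s⁻¹)
    second nucleophile + intermediate → other capture product (k = 0.350 L mol⁻¹ s⁻¹)
    intermediate → solvolysis product (k = 0.130 s⁻¹)
    starting material → intermediate (k = 0.00130 s⁻¹)

In the neighbouring flask, otherwise the same but with 0.90 M of second nucleophile, the same S gives h = 68.5%. That flask gives 70.5% at 20 s and 61.9% at 5.0 h, and at 5.00 h it has 4.33% of its own charge of second nucleophile left.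

The earlier runs and the new flask were computed for substances that don't exist.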